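**Retrosynthetic overview**

1. Ring atoms are numbered O1–O2–C3–C4–C4a–O5–C6(=O)–C7–C7a (C7a joins O1 and C4a). C3 carries CH3 and the 10-phenyldecyl chain; C4a carries CH3.
2. Key disconnection: C7–C6 (with C6–O5) and O1–C7a are made together. The acyclic hydroperoxy vinyl carbinol 14 and CO are joined by a palladium-catalysed peroxy-carbonylative bicyclisation, and the γ-lactone is closed through the new C7–C6 bond.
3. Enabling feature: C7a (peroxide oxygen) and C4a (lactone oxygen) are neighbours, and C7 is the only atom between C7a and C6. A vinyl group on the C4a carbinol therefore takes the C3 hydroperoxide at its inner carbon, while palladium on the outer carbon, chelated by the C4a–OH, sits one CO away from the cis-fused five-membered lactone.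
4. 14 comes from (R,R)-epoxide 11 by invertive perhydrolysis at the tertiary carbon (sets C3). The C1′ hydroxyl this leaves is silylated, then removed at the end by dehydration and diimide reduction. 11 comes from dienol 10 by Shi epoxidation; 10 from (S)-2-methylglycidol 3 (C4a stereocentre), acetylide, Me3Al and iodide 2.
5. Ring order: 1,2-dioxane first, γ-lactone second, both within step 10; C7a is set there by the cis ring fusion.

Key step: step 10

Assumption: the opening of the tertiary epoxide carbon by H2O2 (step 8) is taken to be invertive, and the D-fructose-derived Shi ketone is taken to give the (R,R)-epoxide from the (E)-trisubstituted alkene (step 7), as the usual models for both reactions predict.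

**Route**

Step 1
Reactants: 1 9-phenylnonan-1-ol
Product: 2 (9-iodononyl)benzene
Conditions: I2, PPh3, imidazole, CH2Cl2, 0 °C → rt
Reagents that add atoms: iodine, II
Why: Appel-type iodination of a primary alcohol by SN2 displacement of the alkoxyphosphonium ion, with no stereocentre involved.

Step 2
Reactants: 3 (S)-2-methylglycidol
Product: 4 (R)-2-methylpent-4-yne-1,2-diol
Conditions: LiC≡CH·H2NCH2CH2NH2 (3 equiv), DMSO, 0 °C → rt; then H2O
Reagents that add atoms: lithium acetylide–ethylenediamine complex, [Li+].[C-]#C.NCCN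
Why: SN2 opening of the 2,2-disubstituted epoxide at its unhindered CH2 terminus by the acetylide (epoxide alkynylation) leaves the quaternary carbinol carbon untouched, so the descriptor changes from S to R only through the CIP priorities.

Step 3
Reactants: 4 (R)-2-methylpent-4-yne-1,2-diol
Product: 6 (2R,4E)-5-iodo-2,4-dimethylpent-4-ene-1,2-diol, via alkenylalane 5 (not isolated)
Conditions: Me3Al (4 equiv), Cp2ZrCl2 (0.5 equiv), CH2Cl2, 0 °C → rt; then I2, THF, −30 → 0 °C; aq. NaHCO3/Na2S2O3
Reagents that add atoms: trimethylaluminium, C[Al](C)C; iodine, II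
Why: Negishi zirconium-catalysed methylalumination adds CH3 and Al syn across the terminal alkyne with CH3 on the inner carbon, and iodinolysis of the alkenyl–Al bond with retention should give the (E)-iodide.

Step 4
Reactants: 2 (9-iodononyl)benzene; 6 (2R,4E)-5-iodo-2,4-dimethylpent-4-ene-1,2-diol
Product: 8 (2R,4E)-2,4-dimethyl-14-phenyltetradec-4-ene-1,2-diol, via alkylzinc iodide 7 (not isolated)
Conditions: 2, Zn, LiCl, THF, 40 °C; then 6, Pd(OAc)2 (2 mol %), SPhos (4 mol %), THF, rt
Reagents that add atoms: none
Why: Negishi sp3–sp2 cross-coupling (zinc insertion into the primary iodide, then palladium catalysis) should proceed with retention of the alkene geometry and tolerate the free hydroxyl groups.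

Step 5
Reactants: 8 (2R,4E)-2,4-dimethyl-14-phenyltetradec-4-ene-1,2-diol
Product: 9 (2R,4E)-2-hydroxy-2,4-dimethyl-14-phenyltetradec-4-enal
Conditions: SO3·pyridine, DMSO, i-Pr2NEt, CH2Cl2, 0 °C
Reagents that add atoms: none
Why: Parikh–Doering oxidation converts the primary alcohol of the 1,2-diol into the aldehyde without glycol cleavage, the tertiary hydroxyl being unable to oxidise and the α-carbon carrying no hydrogen that could epimerise.

Step 6
Reactants: 9 (2R,4E)-2-hydroxy-2,4-dimethyl-14-phenyltetradec-4-enal
Product: 10 (3R,5E)-3,5-dimethyl-15-phenylpentadeca-1,5-dien-3-ol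
Conditions: Ph3PCH3Br, KOtBu (excess), THF, 0 °C → rt
Reagents that add atoms: methyltriphenylphosphonium bromide, C[P+](c1ccccc1)(c1ccccc1)c1ccccc1.[Br-]
Why: Wittig methylenation of the aldehyde with the non-stabilised ylide, used in excess to absorb the tertiary O–H, should give the vinyl carbinol.

Step 7
Reactants: 10 (3R,5E)-3,5-dimethyl-15-phenylpentadeca-1,5-dien-3-ol
Product: 11 (2R)-2-methyl-1-[(2R,3R)-2-methyl-3-(9-phenylnonyl)oxiran-2-yl]but-3-en-2-ol
Conditions: Shi ketone from D-fructose (30 mol %), KHSO5 (as 2KHSO5·KHSO4·K2SO4), K2CO3, Bu4NHSO4, MeCN–CH2(OMe)2–aq. Na2B4O7, 0 °C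
Reagents that add atoms: potassium peroxymonosulfate, [K+].[O-]S(=O)(=O)OO
Why: Shi asymmetric epoxidation (chiral dioxirane, spiro transition state) is selective for the electron-rich trisubstituted alkene over the vinyl group, and the D-fructose-derived ketone is expected to deliver oxygen to the face that gives the (R,R)-epoxide under reagent control.

Step 8
Reactants: 11 (2R)-2-methyl-1-[(2R,3R)-2-methyl-3-(9-phenylnonyl)oxiran-2-yl]but-3-en-2-ol
Product: 12 (3R,5S,6R)-5-hydroperoxy-3,5-dimethyl-15-phenylpentadec-1-ene-3,6-diol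
Conditions: H2O2 (anhydrous, in Et2O, 10 equiv), H3PMo12O40 (2 mol %), Et2O, 0 °C → rt
Reagents that add atoms: hydrogen peroxide, OO
Why: Acid-catalysed perhydrolysis of the epoxide opens the tertiary C–O bond by backside attack of H2O2 (borderline SN2 at the carbon best able to carry positive charge), so C5 is inverted and the tertiary hydroperoxide stereocentre follows from the epoxide configuration.

Step 9
Reactants: 12 (3R,5S,6R)-5-hydroperoxy-3,5-dimethyl-15-phenylpentadec-1-ene-3,6-diol
Product: 14 (3R,5S,6R)-5-hydroperoxy-3,5-dimethyl-15-phenyl-6-(triethylsilyloxy)pentadec-1-en-3-ol, via bis(triethylsilyl) derivative 13 (not isolated)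
Conditions: Et3SiCl (2.2 equiv), imidazole, DMF, 0 °C; then K2CO3 (cat.), MeOH, 0 °C
Reagents that add atoms: chlorotriethylsilane, CC[Si](Cl)(CC)CC
Why: Silylation should take the hydroperoxide and the secondary hydroxyl but not the tertiary allylic hydroxyl, and mild methanolysis then cleaves only the far more labile Si–OO bond (selective protection of the side-chain hydroxyl).

Step 10
Reactants: 14 (3R,5S,6R)-5-hydroperoxy-3,5-dimethyl-15-phenyl-6-(triethylsilyloxy)pentadec-1-en-3-ol
Product: 17 (3S,4aR,7aR)-3,4a-dimethyl-3-[(1R)-10-phenyl-1-(triethylsilyloxy)decyl]-3,4,4a,7a-tetrahydrofuro[3,2-c][1,2]dioxin-6(7H)-one, via alkylpalladium chloride 15 (not isolated), via acylpalladium chloride 16 (not isolated)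
Conditions: PdCl2(MeCN)2 (10 mol %), p-benzoquinone (2 equiv), NaOAc (1 equiv), CO (1 atm), THF, 0 °C → rt
Reagents that add atoms: carbon monoxide, [C-]#[O+]
Why: Proposed new method: Divalent palladium bound to the vinyl group is attacked anti at the inner alkene carbon (C7a) by the terminal oxygen of the tertiary hydroperoxide (Wacker-type peroxypalladation), which closes the 1,2-dioxane in a 6-exo-trig mode and leaves palladium on C7, held in a five-membered chelate by the C4a hydroxyl (15); migratory insertion of CO into the Pd–C7 bond makes the C7–C6 bond (16) and the acylpalladium is captured by the chelated hydroxyl, so the five-membered γ-lactone closes through C7–C6–O5 while zerovalent palladium is returned to the divalent state by benzoquinone. The closest known reactions are the palladium-catalysed 6-exo cyclisation of γ,δ-unsaturated tertiary hydroperoxides to 1,2-dioxanes and the palladium-catalysed oxycarbonylation–lactonisation of ene-diols to cis-fused bicyclic lactones; the proposal merges them, with a hydroperoxide as the first nucleophile. The new stereocentre C7a is set in the chair-like transition state of the dioxane closure, in which the silyloxyalkyl group on C3, the methyl on C4a and the C7 methylene are equatorial and the C4a–OH is axial, which places O5 and C7 cis, the only relationship that the hydroxyl chelate and the five-membered lactone accept. Because peroxypalladation is reversible, material that adds with the other facial sense can return and be drained through this diastereomer. The step needs 6-exo rather than 7-endo attack (secured by Markovnikov addition to the inner carbon), CO insertion rather than β-elimination (secured by the CO atmosphere and the chelate), and the hydroperoxide rather than an alcohol as ring-closing nucleophile (secured by silylation of the side-chain hydroxyl, which could otherwise close a tetrahydropyran in the same mode).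

Step 11
Reactants: 17 (3S,4aR,7aR)-3,4a-dimethyl-3-[(1R)-10-phenyl-1-(triethylsilyloxy)decyl]-3,4,4a,7a-tetrahydrofuro[3,2-c][1,2]dioxin-6(7H)-one
Product: 18 (3S,4aR,7aR)-3-[(1R)-1-hydroxy-10-phenyldecyl]-3,4a-dimethyl-3,4,4a,7a-tetrahydrofuro[3,2-c][1,2]dioxin-6(7H)-one
Conditions: HF·pyridine, pyridine, THF, 0 °C
Reagents that add atoms: none
Why: Fluoride-mediated cleavage of the triethylsilyl ether (desilylation) under buffered conditions should leave the peroxide and the lactone untouched.

Step 12
Reactants: 18 (3S,4aR,7aR)-3-[(1R)-1-hydroxy-10-phenyldecyl]-3,4a-dimethyl-3,4,4a,7a-tetrahydrofuro[3,2-c][1,2]dioxin-6(7H)-one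
Product: 19 (3S,4aR,7aR)-3,4a-dimethyl-3-[(E)-10-phenyldec-1-en-1-yl]-3,4,4a,7a-tetrahydrofuro[3,2-c][1,2]dioxin-6(7H)-one
Conditions: Ph2S[OC(CF3)2Ph]2 (Martin sulfurane, 2 equiv), CH2Cl2, rt
Reagents that add atoms: none
Why: Martin sulfurane dehydration of the secondary alcohol by E2 elimination through the alkoxysulfonium ion can only use the side-chain CH2 hydrogens, and ionisation is disfavoured by the neighbouring peroxide-bearing carbon, so the alkene should form away from the ring without touching the stereocentres.

Step 13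
Reactants: 19 (3S,4aR,7aR)-3,4a-dimethyl-3-[(E)-10-phenyldec-1-en-1-yl]-3,4,4a,7a-tetrahydrofuro[3,2-c][1,2]dioxin-6(7H)-one
Product: 20 (3R,4aR,7aR)-3,4a-dimethyl-3-(10-phenyldecyl)-3,4,4a,7a-tetrahydrofuro[3,2-c][1,2]dioxin-6(7H)-one
Conditions: KO2CN=NCO2K, AcOH, CH2Cl2–MeOH, 0 °C → rt
Reagents that add atoms: none
Why: Diimide reduction (concerted syn transfer of H2) saturates the disubstituted alkene and spares O–O bonds and lactones, which a metal-catalysed hydrogenation would not.

**Compound list**

1 | 9-phenylnonan-1-ol | OCCCCCCCCCc1ccccc1 | starting material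
2 | (9-iodononyl)benzene | ICCCCCCCCCc1ccccc1 | intermediate
3 | (S)-2-methylglycidol, (S)-(2-methyloxiran-2-yl)methanol | C[C@]1(CO)CO1 | starting material
4 | (R)-2-methylpent-4-yne-1,2-diol | C#CC[C@@](C)(O)CO | intermediate
5 | (E)-alkenyldimethylalane from 4, both hydroxyls as dimethylaluminium alkoxides | C[Al](C)/C=C(\C)C[C@@](C)(O[Al](C)C)CO[Al](C)C | intermediate (not isolated)
6 | (2R,4E)-5-iodo-2,4-dimethylpent-4-ene-1,2-diol | I/C=C(\C)C[C@@](C)(O)CO | intermediate
7 | (9-phenylnonyl)zinc iodide | I[Zn]CCCCCCCCCc1ccccc1 | intermediate (not isolated)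
8 | (2R,4E)-2,4-dimethyl-14-phenyltetradec-4-ene-1,2-diol | C/C(=C\CCCCCCCCCc1ccccc1)C[C@@](C)(O)CO | intermediate
9 | (2R,4E)-2-hydroxy-2,4-dimethyl-14-phenyltetradec-4-enal | C/C(=C\CCCCCCCCCc1ccccc1)C[C@@](C)(O)C=O | intermediate
10 | (3R,5E)-3,5-dimethyl-15-phenylpentadeca-1,5-dien-3-ol | C/C(=C\CCCCCCCCCc1ccccc1)C[C@@](C)(O)C=C | intermediate
11 | (2R)-2-methyl-1-[(2R,3R)-2-methyl-3-(9-phenylnonyl)oxiran-2-yl]but-3-en-2-ol | C[C@]1(C[C@@](C)(O)C=C)O[C@@H]1CCCCCCCCCc1ccccc1 | intermediate
12 | (3R,5S,6R)-5-hydroperoxy-3,5-dimethyl-15-phenylpentadec-1-ene-3,6-diol | C=C[C@](C)(O)C[C@](C)(OO)[C@H](O)CCCCCCCCCc1ccccc1 | intermediate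
13 | (3R,5S,6R)-3,5-dimethyl-15-phenyl-6-(triethylsilyloxy)-5-(triethylsilylperoxy)pentadec-1-en-3-ol | C=C[C@](C)(O)C[C@](C)(OO[Si](CC)(CC)CC)[C@H](O[Si](CC)(CC)CC)CCCCCCCCCc1ccccc1 | intermediate (not isolated)
14 | (3R,5S,6R)-5-hydroperoxy-3,5-dimethyl-15-phenyl-6-(triethylsilyloxy)pentadec-1-en-3-ol | C=C[C@](C)(O)C[C@](C)(OO)[C@H](O[Si](CC)(CC)CC)CCCCCCCCCc1ccccc1 | intermediate
15 | {(3S,4R,6S)-4-hydroxy-4,6-dimethyl-6-[(1R)-10-phenyl-1-(triethylsilyloxy)decyl]-1,2-dioxan-3-yl}methylpalladium chloride | C[C@@]1([C@H](O[Si](CC)(CC)CC)CCCCCCCCCc2ccccc2)C[C@@](C)(O)[C@@H](C[Pd]Cl)OO1 | intermediate (not isolated)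
16 | {(3R,4R,6S)-4-hydroxy-4,6-dimethyl-6-[(1R)-10-phenyl-1-(triethylsilyloxy)decyl]-1,2-dioxan-3-yl}acetylpalladium chloride | C[C@@]1([C@H](O[Si](CC)(CC)CC)CCCCCCCCCc2ccccc2)C[C@@](C)(O)[C@@H](CC(=O)[Pd]Cl)OO1 | intermediate (not isolated)
17 | (3S,4aR,7aR)-3,4a-dimethyl-3-[(1R)-10-phenyl-1-(triethylsilyloxy)decyl]-3,4,4a,7a-tetrahydrofuro[3,2-c][1,2]dioxin-6(7H)-one | C[C@@]1([C@H](O[Si](CC)(CC)CC)CCCCCCCCCc2ccccc2)C[C@@]2(C)OC(=O)C[C@H]2OO1 | intermediate
18 | (3S,4aR,7aR)-3-[(1R)-1-hydroxy-10-phenyldecyl]-3,4a-dimethyl-3,4,4a,7a-tetrahydrofuro[3,2-c][1,2]dioxin-6(7H)-one | C[C@@]1([C@H](O)CCCCCCCCCc2ccccc2)C[C@@]2(C)OC(=O)C[C@H]2OO1 | intermediate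
19 | (3S,4aR,7aR)-3,4a-dimethyl-3-[(E)-10-phenyldec-1-en-1-yl]-3,4,4a,7a-tetrahydrofuro[3,2-c][1,2]dioxin-6(7H)-one | C[C@@]1(/C=C/CCCCCCCCc2ccccc2)C[C@@]2(C)OC(=O)C[C@H]2OO1 | intermediate
20 | (3R,4aR,7aR)-3,4a-dimethyl-3-(10-phenyldecyl)-3,4,4a,7a-tetrahydrofuro[3,2-c][1,2]dioxin-6(7H)-one (cis-fused 1,2-dioxane γ-lactone) | C[C@@]1(CCCCCCCCCCc2ccccc2)C[C@@]2(C)OC(=O)C[C@H]2OO1 | target

**Step count**

Total steps: 13. Longest linear sequence: 12 steps (3 → 20, steps 2–13); step 1 prepares the coupling partner 2.

**Steps most likely to fail**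

Step 10 (proposed new method). What may go wrong: reduction of the O–O bond by zerovalent palladium or by the palladium–CO couple, with the hydroperoxide acting as the oxidant; or loss of the peroxide from the alkylpalladium by β-elimination before CO inserts. The fallback uses known chemistry and closes the lactone through the same C7–C6 bond. It sets out from 14, which with Hg(OAc)2 in CH2Cl2 and then aqueous KCl should undergo cycloperoxymercuration (6-exo, Markovnikov, reversible and under the same chair control) to the organomercurial chloro{[(3S,4R,6S)-4-hydroxy-4,6-dimethyl-6-[(1R)-10-phenyl-1-(triethylsilyloxy)decyl]-1,2-dioxan-3-yl]methyl}mercury F1. The hydroperoxide is thus consumed before any palladium is present. F1 with Li2PdCl4 (1 equiv), NaOAc and CO (1 atm) in THF should transmetallate to palladium, insert CO and lactonise (carbonylation of an organomercurial through palladium), and the route is rejoined at 17.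

Step 8. What may go wrong: loss of stereospecificity through ionisation at the tertiary carbon, participation of the tertiary C3 hydroxyl in the opening (oxetane formation and net retention), or acid-promoted ionisation of the tertiary allylic alcohol. The fallback sets out from 10 and introduces the peroxide by radical chemistry instead. Mukaiyama–Isayama hydroperoxysilylation (Co(acac)2 cat., O2, Et3SiH, ClCH2CH2Cl, rt) of the trisubstituted alkene should give the silyl peroxide (3R,5RS)-3,5-dimethyl-15-phenyl-5-(triethylsilylperoxy)pentadec-1-en-3-ol F2, which carries no oxygen on C6. Desilylation (Bu4NF, AcOH, THF, 0 °C) should give the hydroperoxide (3R,5RS)-5-hydroperoxy-3,5-dimethyl-15-phenylpentadec-1-en-3-ol F3. F3 under the conditions of step 10 should give 20 directly, so steps 7, 9 and 11–13 fall away and the route is rejoined at 20. The price is that C3 is no longer controlled: both C3 epimers would form and would have to be separated by preparative HPLC.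

Step 12. What may go wrong: a 1,2-shift or fragmentation of the alkoxysulfonium intermediate next to the peroxide-bearing quaternary carbon instead of clean E2 elimination, or failure of the hindered carbinol to react. The fallback sets out from 18 and removes the oxygen by radical deoxygenation. 1,1′-Thiocarbonyldiimidazole (DMAP, CH2Cl2, rt) should give the thiocarbamate O-{(1R)-1-[(3S,4aR,7aR)-3,4a-dimethyl-6-oxohexahydrofuro[3,2-c][1,2]dioxin-3-yl]-10-phenyldecyl} 1H-imidazole-1-carbothioate F4. Barton–McCombie reduction of F4 (Bu3SnH in high concentration, Et3B/air, toluene, 0 °C, so that hydrogen transfer outruns attack of the β-peroxy radical on the O–O bond) should give 20 directly. Steps 12 and 13 are bypassed and the route is rejoined at 20.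

**Further compounds**

F1 | step 10 | chloro{[(3S,4R,6S)-4-hydroxy-4,6-dimethyl-6-[(1R)-10-phenyl-1-(triethylsilyloxy)decyl]-1,2-dioxan-3-yl]methyl}mercury | C[C@@]1([C@H](O[Si](CC)(CC)CC)CCCCCCCCCc2ccccc2)C[C@@](C)(O)[C@@H](C[Hg]Cl)OO1
F2 | step 8 | (3R,5RS)-3,5-dimethyl-15-phenyl-5-(triethylsilylperoxy)pentadec-1-en-3-ol | C=C[C@](C)(O)CC(C)(OO[Si](CC)(CC)CC)CCCCCCCCCCc1ccccc1
F3 | step 8 | (3R,5RS)-5-hydroperoxy-3,5-dimethyl-15-phenylpentadec-1-en-3-ol | C=C[C@](C)(O)CC(C)(OO)CCCCCCCCCCc1ccccc1
F4 | step 12 | O-{(1R)-1-[(3S,4aR,7aR)-3,4a-dimethyl-6-oxohexahydrofuro[3,2-c][1,2]dioxin-3-yl]-10-phenyldecyl} 1H-imidazole-1-carbothioate | C[C@@]1([C@H](OC(=S)n3ccnc3)CCCCCCCCCc2ccccc2)C[C@@]2(C)OC(=O)C[C@H]2OO1
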